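Ring B (C5–C10) is opened across C9–C10 and C7–C8. The route exploits the oxygenated C6 that sits between sp2 C5 and oxygenated C7, next to the contiguous C8 (secondary methyl) and C9 (quaternary) centres. At the enol-ether level (C5=C6–OSi) this ring is a Diels–Alder retron. A catalytic enantioselective [4+2] joins a ring-A 2-silyloxy-1-acetoxy diene (C10=C5–C6(OTBS)=C7H–OAc) with a linalool-derived (E)-2-alkylidene enal (C8=C9, carrying the complete C11–C16 side chain and C20 as CHO). It builds ring B, both C–C bonds and the C7/C8/C9 stereotriad at once. Aldehyde-to-methyl reduction, dehydrogenation to the Δ5(10)-6-ketone, ketone reduction and desilylation complete the synthesis.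

Key step: step 8

Remark: halimane numbering is used (ring A: C1–C3 CH2, C4 CMe2 with C18/C19; ring fusion C5/C10; ring B: C6, C7, C8 with Me C17, C9 with Me C20 and side chain C11–C12–C13(Me C16)–C14=C15); (S)-(+)-linalool is assumed to be available in high enantiomeric purity, and the sense of induction of the oxazaborolidinium catalyst is assigned from its formyl C–H···O binding model (the enantiomeric catalyst would be used if the opposite sense were found).

Step 1
Reactants: 1 (S)-(+)-linalool
Product: 2 triethyl{[(3S)-3,7-dimethylocta-1,6-dien-3-yl]oxy}silane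
Conditions: TESOTf, 2,6-lutidine, CH2Cl2, −78 → 0 °C
Reagents that add atoms: triethylsilyl trifluoromethanesulfonate, CC[Si](CC)(CC)OS(=O)(=O)C(F)(F)F
Why: Silyl triflate silylation (silyl ether protection) of the hindered tertiary allylic alcohol should proceed without touching the C13 stereocentre.

Step 2
Reactants: 2 triethyl{[(3S)-3,7-dimethylocta-1,6-dien-3-yl]oxy}silane
Product: 4 (4S)-4-methyl-4-[(triethylsilyl)oxy]hex-5-enal, via secondary ozonide 3 (not isolated)
Conditions: O3, CH2Cl2, −78 °C (Sudan Red 7B end point); then PPh3, −78 °C → rt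
Reagents that add atoms: ozone, O=[O+][O-]
Why: Chemoselective ozonolysis should cleave the electron-rich trisubstituted alkene much faster than the vinyl group on the oxygenated quaternary carbon, and reductive work-up gives the aldehyde.

Step 3
Reactants: 4 (4S)-4-methyl-4-[(triethylsilyl)oxy]hex-5-enal
Product: 5 triethyl{[(3S)-7-methoxy-3-methylhepta-1,6-dien-3-yl]oxy}silane (E/Z mixture)
Conditions: MeOCH2PPh3Cl, KHMDS, THF, 0 °C → rt
Reagents that add atoms: (methoxymethyl)triphenylphosphonium chloride, COC[P+](c1ccccc1)(c1ccccc1)c1ccccc1.[Cl-]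
Why: Wittig methoxymethylenation of an unhindered aldehyde adds the carbon that becomes C20; the E/Z ratio of the enol ether is irrelevant.

Step 4
Reactants: 5 triethyl{[(3S)-7-methoxy-3-methylhepta-1,6-dien-3-yl]oxy}silane
Product: 8 (2E,5S)-2-ethylidene-5-methyl-5-[(triethylsilyl)oxy]hept-6-enal, via trimethoxy adduct 6 (not isolated), via β-methoxy aldehyde 7 (not isolated)
Conditions: MeCH(OMe)2, BF3·OEt2 (cat.), CH2Cl2, −78 °C; then PPTS, acetone/H2O, 45 °C; then DBU, rt
Reagents that add atoms: acetaldehyde dimethyl acetal, CC(OC)OC; water, O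
Why: Mukaiyama–Isler enol ether–acetal condensation forms the C8–C9 bond, and acetal hydrolysis with E1cB loss of methanol should give the thermodynamically favoured (E)-2-alkylidene aldehyde (CHO trans to the methyl group).

Step 5
Reactants: 9 2,2-dimethylcyclohexanone
Product: 10 N'-(2,2-dimethylcyclohexylidene)-2,4,6-tri(propan-2-yl)benzenesulfonohydrazide
Conditions: TrisNHNH2, HCl (cat.), THF, rt
Reagents that add atoms: 2,4,6-triisopropylbenzenesulfonyl hydrazide, CC(C)c1cc(C(C)C)c(S(=O)(=O)NN)c(C(C)C)c1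
Why: Acid-catalysed hydrazone formation gives a trisylhydrazone with α-hydrogens on one side only, as required for a regiospecific Shapiro reaction.

Step 6
Reactants: 10 N'-(2,2-dimethylcyclohexylidene)-2,4,6-tri(propan-2-yl)benzenesulfonohydrazide
Product: 13 2-(6,6-dimethylcyclohex-1-en-1-yl)-2-oxoethyl acetate, via vinyllithium 11 (not isolated), via vinylzinc chloride 12 (not isolated)
Conditions: n-BuLi (2.2 equiv), THF, −78 → 0 °C; ZnCl2, 0 °C; then AcOCH2COCl, Pd(PPh3)4 (5 mol%), 0 °C → rt
Reagents that add atoms: acetoxyacetyl chloride, CC(=O)OCC(Cl)=O; n-butyllithium, [Li]CCCC (Li only in 11); zinc chloride, Cl[Zn]Cl (Zn and Cl only in 12)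
Why: The Shapiro reaction gives the cyclohexenyllithium regiospecifically, and transmetalation to zinc followed by Pd-catalysed Negishi acylation with the acid chloride should tolerate the acetate.

Step 7
Reactants: 13 2-(6,6-dimethylcyclohex-1-en-1-yl)-2-oxoethyl acetate
Product: 14 (Z)-2-[(tert-butyldimethylsilyl)oxy]-2-(6,6-dimethylcyclohex-1-en-1-yl)ethenyl acetate
Conditions: TBSOTf, Et3N, CH2Cl2, −78 → 0 °C
Reagents that add atoms: tert-butyldimethylsilyl trifluoromethanesulfonate, CC(C)(C)[Si](C)(C)OS(=O)(=O)C(F)(F)F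
Why: Soft enolisation (silyl triflate/amine) at the more acidic α′-CH2OAc position should give the cross-conjugated silyl enol ether as the Z isomer, with OAc trans to the ring (least A1,3 strain) and therefore "outside" in the s-cis diene.

Step 8
Reactants: 14 (Z)-2-[(tert-butyldimethylsilyl)oxy]-2-(6,6-dimethylcyclohex-1-en-1-yl)ethenyl acetate (1.5 equiv); 8 (2E,5S)-2-ethylidene-5-methyl-5-[(triethylsilyl)oxy]hept-6-enal
Product: 15 (7R,8S,9R,10R,13S)-7-acetoxy-6-[(tert-butyldimethylsilyl)oxy]-13-[(triethylsilyl)oxy]halima-5,14-dien-20-al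
Conditions: (S)-o-tolyl-CBS oxazaborolidine·Tf2NH (20 mol%), CH2Cl2, −78 → −40 °C
Reagents that add atoms: none
Why: This is a Lewis-acid-catalysed normal-demand Diels–Alder reaction in which the oxazaborolidinium binds the formyl group of 8 (B–O bond plus formyl C–H···O contact) and a concerted, asynchronous [4+2] forms C7–C8 first and C9–C10 second; the closest known type is the oxazaborolidinium-catalysed cycloaddition of 2-silyloxy dienes with α-substituted enals. Ring B is closed by intermolecular suprafacial [4π+2π] union of the diene C10=C5–C6=C7 with C8=C9, leaving the C5=C6 silyl enol ether. The relative configuration at C8/C9 (C11 cis to C17, CHO trans) is copied stereospecifically from the (E)-enal, and the absolute configuration is set by the (S)-catalyst, whose aryl group shields one enal face so that the diene adds to the C9-Re/C8-Si face. C7 follows from the (Z)-enol acetate (OAc outside) and the formyl-endo transition state, which should place OAc cis to CHO and trans to C17; C10 is transient and is erased in step 10. The step needs regioselectivity (C7 to the β-carbon C8), secured by the 6-OTBS donor and reinforced by the alkyl-substituted C10 terminus, and chemoselectivity for the catalyst-bound enal over the remote vinyl group.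

Step 9
Reactants: 15 (7R,8S,9R,10R,13S)-7-acetoxy-6-[(tert-butyldimethylsilyl)oxy]-13-[(triethylsilyl)oxy]halima-5,14-dien-20-al
Product: 17 (7R,8S,9S,10S,13S)-7-acetoxy-6-[(tert-butyldimethylsilyl)oxy]-13-[(triethylsilyl)oxy]halima-5,14-diene, via tosylhydrazone 16 (not isolated)
Conditions: TsNHNH2, 4 Å MS, THF, rt; then catecholborane, 0 °C; then NaOAc·3H2O, 60 °C
Reagents that add atoms: p-toluenesulfonyl hydrazide, Cc1ccc(cc1)S(=O)(=O)NN (atoms only in 16)
Why: In this Kabalka-type deoxygenation the aldehyde is the only carbonyl able to condense, catecholborane reduces the C=N bond, and acetate-triggered loss of sulfinate and N2 should leave the C20 methyl group without touching the silyl enol ether, ester or alkenes.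

Step 10
Reactants: 17 (7R,8S,9S,10S,13S)-7-acetoxy-6-[(tert-butyldimethylsilyl)oxy]-13-[(triethylsilyl)oxy]halima-5,14-diene
Product: 18 (7R,8S,9R,13S)-7-acetoxy-13-[(triethylsilyl)oxy]halima-5(10),14-dien-6-one
Conditions: DDQ, 2,4,6-collidine, CH2Cl2, 0 °C → rt
Reagents that add atoms: none
Why: In this DDQ dehydrogenation of a silyl enol ether, removal of the tertiary allylic H-10 should give a silyloxyallyl cation that loses silicon to form the Δ5(10)-6-ketone, with collidine buffering the medium so that the epimerisable C7 centre is preserved.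

Step 11
Reactants: 18 (7R,8S,9R,13S)-7-acetoxy-13-[(triethylsilyl)oxy]halima-5(10),14-dien-6-one
Product: 19 (6S,7R,8S,9R,13S)-7-acetoxy-13-[(triethylsilyl)oxy]halima-5(10),14-dien-6-ol
Conditions: L-Selectride, THF, −78 °C; AcOH quench
Reagents that add atoms: none
Why: 1,2-Reduction of the tetrasubstituted enone by a bulky trialkylborohydride should occur by equatorial attack on the half-chair (7-OAc and 8-Me equatorial), away from axial H-8, placing the new 6-OH pseudo-axial and cis to the 7-acetate (6S), while β,β-disubstitution suppresses conjugate reduction.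

Step 12
Reactants: 19 (6S,7R,8S,9R,13S)-7-acetoxy-13-[(triethylsilyl)oxy]halima-5(10),14-dien-6-ol
Product: 20 (6S,7R,8S,9R,13S)-7-acetoxyhalima-5(10),14-diene-6,13-diol (target)
Conditions: HF·pyridine, pyridine, THF, 0 °C → rt
Reagents that add atoms: none
Why: Buffered fluoride cleavage of the tertiary triethylsilyl ether is non-basic, so it should avoid acetyl migration to O6 and ionisation of the allylic alcohols.

Compound list
1 | (S)-(+)-linalool, (3S)-3,7-dimethylocta-1,6-dien-3-ol | C=C[C@@](C)(O)CCC=C(C)C | starting material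
2 | triethyl{[(3S)-3,7-dimethylocta-1,6-dien-3-yl]oxy}silane | C=C[C@@](C)(O[Si](CC)(CC)CC)CCC=C(C)C | intermediate
3 | secondary ozonide of 2, 3,3-dimethyl-5-{(3S)-3-methyl-3-[(triethylsilyl)oxy]pent-4-en-1-yl}-1,2,4-trioxolane | C=C[C@@](C)(O[Si](CC)(CC)CC)CCC1OOC(C)(C)O1 | intermediate
4 | (4S)-4-methyl-4-[(triethylsilyl)oxy]hex-5-enal | C=C[C@@](C)(O[Si](CC)(CC)CC)CCC=O | intermediate
5 | triethyl{[(3S)-7-methoxy-3-methylhepta-1,6-dien-3-yl]oxy}silane (E/Z mixture) | C=C[C@@](C)(O[Si](CC)(CC)CC)CCC=COC | intermediate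
6 | triethyl{[(3S)-6-(dimethoxymethyl)-7-methoxy-3-methyloct-1-en-3-yl]oxy}silane (diastereomer mixture) | C=C[C@@](C)(O[Si](CC)(CC)CC)CCC(C(C)OC)C(OC)OC | intermediate
7 | (5S)-2-(1-methoxyethyl)-5-methyl-5-[(triethylsilyl)oxy]hept-6-enal (diastereomer mixture) | C=C[C@@](C)(O[Si](CC)(CC)CC)CCC(C(C)OC)C=O | intermediate
8 | (2E,5S)-2-ethylidene-5-methyl-5-[(triethylsilyl)oxy]hept-6-enal | C=C[C@@](C)(O[Si](CC)(CC)CC)CC/C(C=O)=C\C | intermediate
9 | 2,2-dimethylcyclohexanone | CC1(C)CCCCC1=O | starting material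
10 | N'-(2,2-dimethylcyclohexylidene)-2,4,6-tri(propan-2-yl)benzenesulfonohydrazide | CC(C)c1cc(C(C)C)c(S(=O)(=O)NN=C2CCCCC2(C)C)c(C(C)C)c1 | intermediate
11 | (6,6-dimethylcyclohex-1-en-1-yl)lithium | [Li]C1=CCCCC1(C)C | intermediate
12 | chloro(6,6-dimethylcyclohex-1-en-1-yl)zinc | Cl[Zn]C1=CCCCC1(C)C | intermediate
13 | 2-(6,6-dimethylcyclohex-1-en-1-yl)-2-oxoethyl acetate | CC(=O)OCC(=O)C1=CCCCC1(C)C | intermediate
14 | (Z)-2-[(tert-butyldimethylsilyl)oxy]-2-(6,6-dimethylcyclohex-1-en-1-yl)ethenyl acetate | CC(=O)O/C=C(/C1=CCCCC1(C)C)O[Si](C)(C)C(C)(C)C | intermediate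
15 | (7R,8S,9R,10R,13S)-7-acetoxy-6-[(tert-butyldimethylsilyl)oxy]-13-[(triethylsilyl)oxy]halima-5,14-dien-20-al (C9 bears CHO and the side chain, C8 Me, C7 OAc, C5=C6 silyl enol ether, H on C10) | O=C[C@@]1(CC[C@](C)(O[Si](CC)(CC)CC)C=C)[C@H](C)[C@@H](OC(C)=O)C(O[Si](C)(C)C(C)(C)C)=C2[C@H]1CCCC2(C)C | intermediate
16 | 20-(p-toluenesulfonyl)hydrazone of 15 | Cc1ccc(cc1)S(=O)(=O)NN=C[C@@]1(CC[C@](C)(O[Si](CC)(CC)CC)C=C)[C@H](C)[C@@H](OC(C)=O)C(O[Si](C)(C)C(C)(C)C)=C2[C@H]1CCCC2(C)C | intermediate
17 | (7R,8S,9S,10S,13S)-7-acetoxy-6-[(tert-butyldimethylsilyl)oxy]-13-[(triethylsilyl)oxy]halima-5,14-diene | C[C@@]1(CC[C@](C)(O[Si](CC)(CC)CC)C=C)[C@H](C)[C@@H](OC(C)=O)C(O[Si](C)(C)C(C)(C)C)=C2[C@H]1CCCC2(C)C | intermediate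
18 | (7R,8S,9R,13S)-7-acetoxy-13-[(triethylsilyl)oxy]halima-5(10),14-dien-6-one | C[C@@]1(CC[C@](C)(O[Si](CC)(CC)CC)C=C)[C@H](C)[C@@H](OC(C)=O)C(=O)C2=C1CCCC2(C)C | intermediate
19 | (6S,7R,8S,9R,13S)-7-acetoxy-13-[(triethylsilyl)oxy]halima-5(10),14-dien-6-ol | C[C@@]1(CC[C@](C)(O[Si](CC)(CC)CC)C=C)[C@H](C)[C@@H](OC(C)=O)[C@@H](O)C2=C1CCCC2(C)C | intermediate
20 | (6S,7R,8S,9R,13S)-7-acetoxyhalima-5(10),14-diene-6,13-diol, i.e. (1S,2R,3S,4R)-1-hydroxy-4-[(3S)-3-hydroxy-3-methylpent-4-en-1-yl]-3,4,8,8-tetramethyl-1,2,3,4,5,6,7,8-octahydronaphthalen-2-yl acetate | C=C[C@@](C)(O)CC[C@@]1(C)C2=C([C@H](O)[C@H](OC(C)=O)[C@H]1C)C(C)(C)CCC2 | target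

Total step count: 12. Longest linear sequence: 9 steps (steps 1–4, then 8–12); the diene branch (steps 5–7) is three steps.

Steps most likely to fail

Step 8. The cycloaddition may stall because the 2,3-disubstituted diene is sterically encumbered and its 1-acetoxy group lowers the nucleophilicity of C7. The acidic catalyst could then strip the silyl group from the diene before ring formation, or facial control could erode. Fallback: the C7 oxygen is introduced after ring B is made. From 10, the Shapiro/zinc sequence of step 6 (via 11 and 12) is run with acetyl chloride to give 1-(6,6-dimethylcyclohex-1-en-1-yl)ethan-1-one F1. TBSOTf/Et3N gives the more reactive, unsubstituted 2-silyloxy diene tert-butyl{[1-(6,6-dimethylcyclohex-1-en-1-yl)ethenyl]oxy}dimethylsilane F2. Cycloaddition with 8 under the step-8 catalyst should give the 7-deacetoxy analogue of 15 F3. The conditions of step 9 convert it, through the 20-tosylhydrazone of F3 F4, into the 7-deacetoxy analogue of 17 F5. DDQ/collidine gives the 7-deacetoxy analogue of 18 F6. α′-Acetoxylation with Mn(OAc)3·2H2O in benzene at reflux, with the acetate expected trans to the C8 methyl group, returns to 18.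

Step 10. At the fully substituted enol ether carbon C5, DDQ may add through carbon or oxygen instead of removing H-10, or the enol ether may simply be desilylated to the saturated ketone. Fallback: a halogenation–dehydrohalogenation sequence. From 17, NBS in THF at 0 °C should give the 5-bromo-6-ketone from 17 F7, with axial bromine anti to H-10. Dehydrobromination with Li2CO3/LiBr in DMF at 100 °C returns to 18.

Step 11. Hydride may be delivered to the wrong face of the C6 carbonyl (axial attack giving the 6-epimer), or the acetyl group may migrate from O7 to O6 in the alkoxide. Fallback: accept the other epimer and invert it. From 18, Luche reduction (NaBH4, CeCl3·7H2O, MeOH, −78 °C) would give the 6-epimer of 19 F8. Mitsunobu inversion with chloroacetic acid (PPh3, DIAD, toluene) gives the 6-O-chloroacetate of 19 F9. Selective removal of the chloroacetate with thiourea/NaHCO3 in EtOH returns to 19.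

Further compounds
F1 | step 8 | 1-(6,6-dimethylcyclohex-1-en-1-yl)ethan-1-one | CC(=O)C1=CCCCC1(C)C
F2 | step 8 | tert-butyl{[1-(6,6-dimethylcyclohex-1-en-1-yl)ethenyl]oxy}dimethylsilane | C=C(O[Si](C)(C)C(C)(C)C)C1=CCCCC1(C)C
F3 | step 8 | 7-deacetoxy analogue of 15 (6-silyl enol ether, 20-al, same configuration at C8, C9, C10, C13) | O=C[C@@]1(CC[C@](C)(O[Si](CC)(CC)CC)C=C)[C@H](C)CC(O[Si](C)(C)C(C)(C)C)=C2[C@H]1CCCC2(C)C
F4 | step 8 | 20-tosylhydrazone of F3 | Cc1ccc(cc1)S(=O)(=O)NN=C[C@@]1(CC[C@](C)(O[Si](CC)(CC)CC)C=C)[C@H](C)CC(O[Si](C)(C)C(C)(C)C)=C2[C@H]1CCCC2(C)C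
F5 | step 8 | 7-deacetoxy analogue of 17 | C[C@@]1(CC[C@](C)(O[Si](CC)(CC)CC)C=C)[C@H](C)CC(O[Si](C)(C)C(C)(C)C)=C2[C@H]1CCCC2(C)C
F6 | step 8 | 7-deacetoxy analogue of 18 (Δ5(10)-6-ketone) | C[C@@]1(CC[C@](C)(O[Si](CC)(CC)CC)C=C)[C@H](C)CC(=O)C2=C1CCCC2(C)C
F7 | step 10 | 5-bromo-6-ketone from 17 (Br on C5 anti to H-10, trans ring fusion) | C[C@@]1(CC[C@](C)(O[Si](CC)(CC)CC)C=C)[C@H](C)[C@@H](OC(C)=O)C(=O)[C@@]2(Br)[C@H]1CCCC2(C)C
F8 | step 11 | 6-epimer of 19, (6R,7R,8S,9R,13S)-7-acetoxy-13-[(triethylsilyl)oxy]halima-5(10),14-dien-6-ol | C[C@@]1(CC[C@](C)(O[Si](CC)(CC)CC)C=C)[C@H](C)[C@@H](OC(C)=O)[C@H](O)C2=C1CCCC2(C)C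
F9 | step 11 | 6-O-chloroacetate of 19 | C[C@@]1(CC[C@](C)(O[Si](CC)(CC)CC)C=C)[C@H](C)[C@@H](OC(C)=O)[C@@H](OC(=O)CCl)C2=C1CCCC2(C)C
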